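**Retrosynthetic overview**
1. The target is a dimer of one flavan-3-ol, so the interflavan C4–C8 bond is cut last: Friedel–Crafts coupling of a C4-alkoxylated (2R,3R)-5,7-bis(benzyloxy)flavan-3-ol with the same, unmodified flavan-3-ol.
2. The C2/C3 cis pair of that monomer goes back to the racemic flavan-3-one (asymmetric hydrogenation with dynamic kinetic resolution), and the ketone to its 3-benzyloxy-2H-chromene enol ether.
3. Ring C of the chromene is cut at C4–C4a, O1–C8a and O1–C2: a 3,5-bis(benzyloxy)aryne (ring A) plus 2-(benzyloxy)cinnamaldehyde, joined by formal [2+2] at the aldehyde C=O, 4π ring opening and oxa-6π ring closure.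
4. Enabling feature: the ring-A oxygen on C5, ortho to C4a, polarises the C4a≡C8a aryne so that the aldehyde oxygen goes to C8a and the aldehyde carbon to C4a; the C2=C3 bond of the enal makes the opened intermediate an O1=C8a–C4a=C4–C3=C2 oxatriene that closes ring C.
5. Ring order: rings A and B are bought (3,5-bis(benzyloxy)phenol, benzaldehyde); ring C is built once and used for both halves; the halves are then joined and debenzylated.

Key step: step 4

Assumption: the (S),(S) hand of the hydrogenation catalyst in step 6 is taken as the one matched to the (2R)-ketone, by analogy with 2-arylcyclohexanones; if the sense is reversed, the mirror-image complex RuCl2[(R)-xylbinap][(R)-daipen] is the catalyst meant.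

**Route**

Step 1
Reactants: 1 3,5-bis(benzyloxy)phenol
Product: 2 2-bromo-3,5-bis(benzyloxy)phenol
Conditions: NBS (1.0 equiv), CH2Cl2, −78 °C to 0 °C
Reagents that add atoms: N-bromosuccinimide, O=C1CCC(=O)N1Br
Why: Electrophilic aromatic bromination: at low temperature NBS should attack the position ortho to the free hydroxyl (C2, equivalent to C6), because the only other activated position lies between two benzyloxy groups and is more hindered.

Step 2
Reactants: 2 2-bromo-3,5-bis(benzyloxy)phenol
Product: 5 3,5-bis(benzyloxy)-2-(trimethylsilyl)phenyl trifluoromethanesulfonate, via aryl trimethylsilyl ether 3 (not isolated), via lithium silylphenoxide 4 (not isolated)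
Conditions: HMDS, THF, 70 °C, then evaporation; n-BuLi (1.1 equiv), THF, −100 °C; Tf2O (1.2 equiv), −100 °C to rt
Reagents that add atoms: hexamethyldisilazane, C[Si](C)(C)N[Si](C)(C)C; trifluoromethanesulfonic anhydride, O=S(=O)(OS(=O)(=O)C(F)(F)F)C(F)(F)F
Why: Standard three-stage entry to an ortho-silylaryl triflate: O-silylation, bromine–lithium exchange followed by 1,3 O-to-C silyl shift (retro-Brook rearrangement) that puts SiMe3 on the former C–Br carbon, and triflation of the lithium phenoxide so released; the benzyl ethers should tolerate n-BuLi at −100 °C.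

Step 3
Reactants: 6 benzaldehyde, 7 (benzyloxy)acetaldehyde
Product: 9 (2Z)-2-(benzyloxy)-3-phenylprop-2-enal, via aldol adduct 8 (not isolated)
Conditions: 6 (3 equiv), KOH (0.1 equiv), MeOH, 0 °C to rt, slow addition of 7
Reagents that add atoms: none
Why: Crossed aldol (Claisen–Schmidt) condensation in which only 7 can enolise and excess 6 suppresses its self-condensation; E1cB loss of water from 8 gives the conjugated enal with phenyl anti to the formyl group (Z).

Step 4
Reactants: 5 3,5-bis(benzyloxy)-2-(trimethylsilyl)phenyl trifluoromethanesulfonate, 9 (2Z)-2-(benzyloxy)-3-phenylprop-2-enal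
Product: 13 racemic 3,5,7-tris(benzyloxy)-2-phenyl-2H-chromene, via aryne 10 (not isolated), via benzoxete 11 (not isolated), via ortho-quinone methide 12 (not isolated)
Conditions: CsF (3 equiv), 9 (3 equiv), MeCN, 25 °C, slow addition of 5
Reagents that add atoms: none
Why: CsF strips SiMe3 and triflate from 5 to give aryne 10; the aldehyde oxygen of 9 attacks the aryne and the aryl carbon so formed closes on the carbonyl carbon (stepwise formal [2+2]) to benzoxete 11, which opens (4π) to ortho-quinone methide 12, and oxa-6π electrocyclisation of 12 then closes ring C. The closest known reaction type is the annulation of arynes with α,β-unsaturated aldehydes such as cinnamaldehyde to 2H-chromenes, together with the formal [2+2] of alkoxy-arynes with formamide C=O groups. Ring C is closed by a thermal disrotatory 6π electrocyclisation between O1 and C2 of the O1=C8a–C4a=C4–C3=C2 oxatriene, the C8a–O1 and C4a–C4 bonds having been made in the transient four-membered ring. The one new stereocentre, C2, forms without control and 13 is racemic by design, because C2 becomes α to the ketone of 14 and is set in step 6. The step needs regioselectivity (oxygen to C8a, carbon to C4a), which the benzyloxy group on C5 should secure by making the aryne carbon remote from it (C8a) the electrophilic one and by stabilising negative charge at C4a; it also needs chemoselectivity for the C=O group over C=C bonds, which an excess of 9 and slow generation of 10 should secure.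

Step 5
Reactants: 13 racemic 3,5,7-tris(benzyloxy)-2-phenyl-2H-chromene
Product: 14 racemic 5,7-bis(benzyloxy)-2-phenylchroman-3-one
Conditions: 1 M HCl (aq), THF, 25 °C
Reagents that add atoms: water, O
Why: Acid-catalysed enol ether hydrolysis: protonation at C4 gives the C3 oxocarbenium ion, water adds and benzyl alcohol leaves, while the two aryl benzyl ethers are inert and C2 stays racemic.

Step 6
Reactants: 14 racemic 5,7-bis(benzyloxy)-2-phenylchroman-3-one
Product: 15 (2R,3R)-5,7-bis(benzyloxy)-2-phenylchroman-3-ol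
Conditions: RuCl2[(S)-xylbinap][(S)-daipen] (1 mol %), KOtBu (0.2 equiv), H2 (10 atm), i-PrOH/toluene, 25 °C
Reagents that add atoms: none
Why: Noyori-type asymmetric ketone hydrogenation run as a dynamic kinetic resolution (reaction type known for 2-aryl- and 2-alkoxy-cycloalkanones, which give cis alcohols): KOtBu racemises C2 through the enolate, the chiral catalyst should reduce the (2R)-ketone faster, and hydride is delivered to C3 anti to the C2 phenyl group, so that C2 (R) and C3 (R) are set together as the 2,3-cis pair.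

Step 7
Reactants: 15 (2R,3R)-5,7-bis(benzyloxy)-2-phenylchroman-3-ol
Product: 16 (2R,3R,4S)-5,7-bis(benzyloxy)-4-(2-ethoxyethoxy)-2-phenylchroman-3-ol
Conditions: DDQ (2 equiv), 2-ethoxyethanol (5 equiv), CH2Cl2, 25 °C
Reagents that add atoms: 2-ethoxyethanol, CCOCCO
Why: Benzylic oxidation with DDQ: hydride abstraction from C4, which is activated by the 5,7-dioxygenated ring A, and capture of the cation by 2-ethoxyethanol anti to the C3 hydroxyl (the C4 configuration is of no consequence, since C4 is ionised again in step 8), as is standard for benzylated flavan-3-ols.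

Step 8
Reactants: 16 (2R,3R,4S)-5,7-bis(benzyloxy)-4-(2-ethoxyethoxy)-2-phenylchroman-3-ol, 15 (2R,3R)-5,7-bis(benzyloxy)-2-phenylchroman-3-ol
Product: 17 (2R,3R)-5,7-bis(benzyloxy)-8-[(2R,3R,4R)-5,7-bis(benzyloxy)-3-hydroxy-2-phenyl-3,4-dihydro-2H-chromen-4-yl]-2-phenyl-3,4-dihydro-2H-chromen-3-ol
Conditions: 15 (4 equiv), TMSOTf (0.1 equiv), CH2Cl2, −78 °C; Et3N quench
Reagents that add atoms: none
Why: Lewis-acid Friedel–Crafts alkylation: TMSOTf ionises the C4 ether of 16 and C8 of 15, the more nucleophilic ring-A position of a 5,7-dibenzyloxyflavan, should attack the cation anti to the pseudo-axial C3 hydroxyl of the 2,3-cis unit, which sets C4 as 4R (3,4-trans); a four-fold excess of 15, recovered afterwards, suppresses further alkylation of 17.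

Step 9
Reactants: 17 (2R,3R)-5,7-bis(benzyloxy)-8-[(2R,3R,4R)-5,7-bis(benzyloxy)-3-hydroxy-2-phenyl-3,4-dihydro-2H-chromen-4-yl]-2-phenyl-3,4-dihydro-2H-chromen-3-ol
Product: 18 (2R,3R)-8-[(2R,3R,4R)-3,5,7-trihydroxy-2-phenyl-3,4-dihydro-2H-chromen-4-yl]-2-phenyl-3,4-dihydro-2H-chromene-3,5,7-triol
Conditions: H2 (1 atm), Pd(OH)2/C, THF/MeOH/H2O, 25 °C
Reagents that add atoms: none
Why: Hydrogenolysis of the four aryl benzyl ethers over Pd(OH)2/C under neutral conditions, which should leave the interflavan bond, the two C2–O1 benzylic ether bonds and all five stereocentres untouched.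

**Compound list**
1 | 3,5-bis(benzyloxy)phenol | Oc1cc(OCc2ccccc2)cc(OCc2ccccc2)c1 | starting material
2 | 2-bromo-3,5-bis(benzyloxy)phenol | Oc1cc(OCc2ccccc2)cc(OCc2ccccc2)c1Br | intermediate
3 | [2-bromo-3,5-bis(benzyloxy)phenoxy]trimethylsilane | C[Si](C)(C)Oc1cc(OCc2ccccc2)cc(OCc2ccccc2)c1Br | intermediate
4 | lithium 3,5-bis(benzyloxy)-2-(trimethylsilyl)phenoxide | [Li+].[O-]c1cc(OCc2ccccc2)cc(OCc2ccccc2)c1[Si](C)(C)C | intermediate
5 | 3,5-bis(benzyloxy)-2-(trimethylsilyl)phenyl trifluoromethanesulfonate | C[Si](C)(C)c1c(OS(=O)(=O)C(F)(F)F)cc(OCc2ccccc2)cc1OCc1ccccc1 | intermediate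
6 | benzaldehyde | O=Cc1ccccc1 | starting material
7 | (benzyloxy)acetaldehyde | O=CCOCc1ccccc1 | starting material
8 | 2-(benzyloxy)-3-hydroxy-3-phenylpropanal (aldol adduct, mixture of racemic diastereomers) | O=CC(OCc1ccccc1)C(O)c1ccccc1 | intermediate
9 | (2Z)-2-(benzyloxy)-3-phenylprop-2-enal | O=C/C(OCc1ccccc1)=C/c1ccccc1 | intermediate
10 | 3,5-bis(benzyloxy)benzyne (1,2-didehydro-3,5-bis(benzyloxy)benzene) | C1#CC(OCc2ccccc2)=CC(OCc2ccccc2)=C1 | intermediate
11 | 3,5-bis(benzyloxy)-2-[(Z)-1-(benzyloxy)-2-phenylethenyl]-2H-1-benzoxete (racemic) | O1C(/C(OCc2ccccc2)=C/c2ccccc2)c2c1cc(OCc1ccccc1)cc2OCc1ccccc1 | intermediate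
12 | 3,5-bis(benzyloxy)-6-[2-(benzyloxy)-3-phenylprop-2-en-1-ylidene]cyclohexa-2,4-dien-1-one | O=C1C=C(OCc2ccccc2)C=C(OCc2ccccc2)C1=CC(OCc1ccccc1)=Cc1ccccc1 | intermediate
13 | racemic 3,5,7-tris(benzyloxy)-2-phenyl-2H-chromene | C(c1ccccc1)Oc1cc(OCc2ccccc2)c2C=C(OCc3ccccc3)C(c3ccccc3)Oc2c1 | intermediate
14 | racemic 5,7-bis(benzyloxy)-2-phenylchroman-3-one | C(c1ccccc1)Oc1cc(OCc2ccccc2)c2CC(=O)C(c3ccccc3)Oc2c1 | intermediate
15 | (2R,3R)-5,7-bis(benzyloxy)-2-phenylchroman-3-ol | C(c1ccccc1)Oc1cc(OCc2ccccc2)c2c(c1)O[C@H](c1ccccc1)[C@H](O)C2 | intermediate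
16 | (2R,3R,4S)-5,7-bis(benzyloxy)-4-(2-ethoxyethoxy)-2-phenylchroman-3-ol | C(c1ccccc1)Oc1cc(OCc2ccccc2)c2c(c1)O[C@H](c1ccccc1)[C@H](O)[C@H]2OCCOCC | intermediate
17 | (2R,3R)-5,7-bis(benzyloxy)-8-[(2R,3R,4R)-5,7-bis(benzyloxy)-3-hydroxy-2-phenyl-3,4-dihydro-2H-chromen-4-yl]-2-phenyl-3,4-dihydro-2H-chromen-3-ol | C(c1ccccc1)Oc1cc(OCc2ccccc2)c2c(c1)O[C@H](c1ccccc1)[C@H](O)[C@H]2c1c(OCc2ccccc2)cc(OCc2ccccc2)c2c1O[C@H](c1ccccc1)[C@H](O)C2 | intermediate
18 | (2R,3R)-8-[(2R,3R,4R)-3,5,7-trihydroxy-2-phenyl-3,4-dihydro-2H-chromen-4-yl]-2-phenyl-3,4-dihydro-2H-chromene-3,5,7-triol | Oc1cc(O)c2c(c1)O[C@H](c1ccccc1)[C@H](O)[C@H]2c1c(O)cc(O)c2c1O[C@H](c1ccccc1)[C@H](O)C2 | target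

**Step count and risks**

Total step count: 9. Longest linear sequence: 8 steps (steps 1, 2, 4, 5, 6, 7, 8, 9 from compound 1); step 3 is a one-step side branch.

Steps most likely to fail:

1. Step 4. The aryne may be consumed by the electron-rich enol-ether double bond of the chromene already formed or by a second aldehyde molecule, or the first C–O bond may form at both aryne carbons. The fallback builds ring C without an aryne; it sets out from 1 and comes back at 14. Friedel–Crafts alkylation of 1 with (E)-cinnamyl alcohol (H2SO4 on SiO2, CH2Cl2) at the carbon ortho to the hydroxyl gives 3,5-bis(benzyloxy)-2-[(2E)-3-phenylprop-2-en-1-yl]phenol F1. Prilezhaev epoxidation (mCPBA, NaHCO3, CH2Cl2) gives racemic trans-3,5-bis(benzyloxy)-2-[(3-phenyloxiran-2-yl)methyl]phenol F2. With camphorsulfonic acid, the phenol oxygen should open F2 at the benzylic epoxide carbon to give racemic trans-5,7-bis(benzyloxy)-2-phenylchroman-3-ol F3, and Dess–Martin oxidation of F3 gives 14.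

2. Step 6. Racemisation at C2 may not keep pace with reduction, the catalyst may discriminate poorly between the ketone enantiomers, or the ketone may condense with itself under base. The fallback sets the two stereocentres by substrate control and resolution; it sets out from 14 and comes back at 15. LiBH(s-Bu)3 in THF at −78 °C should add hydride anti to the C2 phenyl group and give racemic cis-5,7-bis(benzyloxy)-2-phenylchroman-3-ol F4. Esterification with (S)-methoxy(phenyl)acetic acid (DCC, DMAP, CH2Cl2) gives the diastereomeric esters (2R,3R)-5,7-bis(benzyloxy)-2-phenylchroman-3-yl (2S)-methoxy(phenyl)acetate F5 and (2S,3S)-5,7-bis(benzyloxy)-2-phenylchroman-3-yl (2S)-methoxy(phenyl)acetate F6, which are separated by chromatography or crystallisation. Methanolysis of F5 (K2CO3, MeOH) gives 15.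

3. Step 8. The dimer may be alkylated further (oligomerisation), so that only a large excess of the nucleophile gives a clean coupling. The fallback caps the electrophilic unit with bromine; it sets out from 15 and comes back at 18. NBS in CH2Cl2 at −78 °C should brominate C8 of 15 to give (2R,3R)-5,7-bis(benzyloxy)-8-bromo-2-phenylchroman-3-ol F7. DDQ and 2-ethoxyethanol as in step 7 give (2R,3R,4S)-5,7-bis(benzyloxy)-8-bromo-4-(2-ethoxyethoxy)-2-phenylchroman-3-ol F8. TMSOTf-mediated coupling of F8 with a slight excess of 15 gives (2R,3R)-5,7-bis(benzyloxy)-8-[(2R,3R,4S)-5,7-bis(benzyloxy)-8-bromo-3-hydroxy-2-phenyl-3,4-dihydro-2H-chromen-4-yl]-2-phenyl-3,4-dihydro-2H-chromen-3-ol F9, whose brominated upper ring should neither self-condense nor be alkylated again. Hydrogenolysis (H2, Pd(OH)2/C, Et3N, THF/MeOH) removes the bromine together with the four benzyl groups and gives 18.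

**Further compounds**
F1 | step 4 | 3,5-bis(benzyloxy)-2-[(2E)-3-phenylprop-2-en-1-yl]phenol | Oc1cc(OCc2ccccc2)cc(OCc2ccccc2)c1C/C=C/c1ccccc1
F2 | step 4 | racemic trans-3,5-bis(benzyloxy)-2-[(3-phenyloxiran-2-yl)methyl]phenol (one enantiomer drawn) | Oc1cc(OCc2ccccc2)cc(OCc2ccccc2)c1C[C@H]1O[C@@H]1c1ccccc1
F3 | step 4 | racemic trans-5,7-bis(benzyloxy)-2-phenylchroman-3-ol ((2R,3S) enantiomer drawn) | C(c1ccccc1)Oc1cc(OCc2ccccc2)c2c(c1)O[C@H](c1ccccc1)[C@@H](O)C2
F4 | step 6 | racemic cis-5,7-bis(benzyloxy)-2-phenylchroman-3-ol ((2R,3R) enantiomer drawn) | C(c1ccccc1)Oc1cc(OCc2ccccc2)c2c(c1)O[C@H](c1ccccc1)[C@H](O)C2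
F5 | step 6 | (2R,3R)-5,7-bis(benzyloxy)-2-phenylchroman-3-yl (2S)-methoxy(phenyl)acetate | C(c1ccccc1)Oc1cc(OCc2ccccc2)c2c(c1)O[C@H](c1ccccc1)[C@H](OC(=O)[C@@H](OC)c1ccccc1)C2
F6 | step 6 | (2S,3S)-5,7-bis(benzyloxy)-2-phenylchroman-3-yl (2S)-methoxy(phenyl)acetate | C(c1ccccc1)Oc1cc(OCc2ccccc2)c2c(c1)O[C@@H](c1ccccc1)[C@@H](OC(=O)[C@@H](OC)c1ccccc1)C2
F7 | step 8 | (2R,3R)-5,7-bis(benzyloxy)-8-bromo-2-phenylchroman-3-ol | C(c1ccccc1)Oc1cc(OCc2ccccc2)c2c(c1Br)O[C@H](c1ccccc1)[C@H](O)C2
F8 | step 8 | (2R,3R,4S)-5,7-bis(benzyloxy)-8-bromo-4-(2-ethoxyethoxy)-2-phenylchroman-3-ol | C(c1ccccc1)Oc1cc(OCc2ccccc2)c2c(c1Br)O[C@H](c1ccccc1)[C@H](O)[C@H]2OCCOCC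
F9 | step 8 | (2R,3R)-5,7-bis(benzyloxy)-8-[(2R,3R,4S)-5,7-bis(benzyloxy)-8-bromo-3-hydroxy-2-phenyl-3,4-dihydro-2H-chromen-4-yl]-2-phenyl-3,4-dihydro-2H-chromen-3-ol | C(c1ccccc1)Oc1cc(OCc2ccccc2)c2c(c1Br)O[C@H](c1ccccc1)[C@H](O)[C@H]2c1c(OCc2ccccc2)cc(OCc2ccccc2)c2c1O[C@H](c1ccccc1)[C@H](O)C2
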